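| flask | starting material | enzyme | remark | time |
|---|---|---|---|---|
| teal | 0.28 mM | 0.92 µM | run made earlier |  |
| ochre | 2.2 mM | 0.92 µM | run made earlier |  |
| violet | 21 mM | 0.92 µM | run made earlier |  |
| beta | 0.25 mM | 0.92 µM |  | 25 min |
| zeta | 0.80 mM | 0.92 µM |  | 25 min |
| epsilon | 2.0 mM | 0.92 µM |  | 25 min |
| alpha | 6.0 mM | 0.92 µM |  | 25 min |
| theta | 20 mM | 0.92 µM |  | 25 min |

- teal (time / min: product / %, starting material / %): 1.50: 11.5, 85.1; 4.00: 27.9, 63.6; 8.00: 49.2, 43.3; 12.0: 59.2, 30.9; 20.0: 75.5, 16.6
- ochre (time / min: product / %, starting material / %): 4.00: 23.3, 60.2; 8.00: 38.1, 38.0; 10.0: 43.0, 32.1; 15.0: 53.0, 20.1; 20.0: 59.7, 14.3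
- violet (time / min: product / %, starting material / %): 1.50: 3.2, 92.8; 4.00: 9.0, 78.5; 8.00: 22.0, 60.2; 12.0: 29.5, 43.9; 20.0: 39.9, 21.4

(each reading ± 1 percentage point)

- the numbers in the tables scatter by 1 percentage point (one standard deviation)
- a reading or a percentage of product counts all its forms, free or not
- the concentration of product that is asked is that of its free form alone
- "hardly changes" means that all values lie within two and a half points (for a concentration: within two and a half percent of the largest)
- a reading of starting material is of its free form alone

* [product] (only what is free in solution) at the end for beta, zeta, epsilon, alpha, theta, in this order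
* the shape of the row from first to last (falls all the way / falls, then rises / rises all the way / rises, then falls / hardly changes)

The ochre run closes short of its charge. At 10.0 min the readings leave a gap of 24.9 %, and at 20.0 min a gap of 26.0 %, while starting material still falls. A product reading counts every form of product, so the level gap reads as product holding one more starting material. Each such pair hides one starting material, and free product is then the reading minus the gap, 33.7 % in ochre.

The quantity to carry is the lock constant, an association constant: bound pairs divided by [starting material] and by [free product]. Ochre at 20.0 min gives 2.45 /mM. The teal run, at its own charge, has a gap of 7.90 % and free product of 67.6 % at 20.0 min, which gives 2.51 /mM. These two runs are separate measurements and stand close, so their mean, 2.48 /mM, is kept.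

The constant opens a second way to free product: total product divided by one plus the lock constant times [starting material]. In the violet run at 20.0 min the two ways part. Subtraction leaves 1.20 %, while the rule gives 3.28 %. Subtraction is the one that cheats here: its scatter of 2.2 percentage points is more than the 1.20 % it leaves.

By the rule, violet at 20.0 min holds 0.689 mM of free product. That is less than the 0.741 mM in ochre, at ten times the charge. The reckoning here therefore expects a row that climbs and then stops climbing at the high charges.

The forecast gives 0.195 mM, 0.51 mM, 0.85 mM, 1.5 mM and 1.3 mM, with the shape rises, then falls. It takes 2 /mM where the reckoning here has 2.48 /mM, and at the top charge it holds that “much product is still locked up”.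

The flasks give 0.195 mM, 0.498 mM, 0.913 mM, 1.54 mM and 1.42 mM: rises, then falls, turning at 11 mM.

    starting material + enzyme → product + enzyme, rate k1*[starting material]*[enzyme]/(1 + ([starting material]/Km1)) (8.90 mM, k = 27000 /M/s)
    2 enzyme → spent catalyst (k = 79000 /M/min)
    starting material + product ⇌ idle adduct, settled at all times (K = 2200 /M)
    2 enzyme ⇌ resting dimer, settled at all times (K = 1.40 × 10⁸ /M)

The hidden pair is the idle adduct. In theta at 25.0 min, product stands at 47.2 % and idle adduct, counted as two, at 80.1 %, beside 12.8 % of starting material. The lock constant turns those values into 1.28 mM of free product, against 1.42 mM. On alpha, with 58.1 % of product and 9.55 % of starting material, it gives 1.44 mM, against 1.54 mM.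

(The numbers in the tables were computed from invented constants.)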